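The ratio of target to substrate at rest is 1.1, and each further step round the ring multiplies the ratio by that step's equilibrium constant, until the last step closes the ring.

substrate 15 mM; time 5.0 d

    target ⇌ isomer of the product A (K1 = 2.1, k1 = 0.0433 /h)
    isomer of the product A ⇌ isomer of the product B (K2 = 1.34, k2 = 0.147 /h)
    substrate ⇌ target (K3 = 1.1, k3 = 0.0753 /h)
    isomer of the product B ⇌ substrate (k4 = 0.0351 /h)

* at 5.0 d, what has stopped the reaction, if anything has (all of the substrate has reacted / it is still moving / forward and back rates have come level)
* how much of the substrate has reacted by 5.0 d
* how much target there is at 5.0 d, in percent of the substrate charged
* how much isomer of the product B there is at 5.0 d, in percent of the substrate charged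
* how much isomer of the product A there is at 5.0 d, in percent of the substrate charged

Nothing enters or leaves this flask, so the four shares of the charge add up to 100 percent. Dividing by the sum of the ratios gives s, the equilibrium share of substrate, meaning the part of the charge that is still substrate once each step runs level: 13.3 %. Each rate is a constant times one concentration, so the charge cancels from s.

| Species | Ratio to substrate | Share at rest |
|---|---|---|
| substrate | 1 | 13.3 % |
| target | 1.10 | 14.7 % |
| isomer of the product A | 2.31 | 30.8 % |
| isomer of the product B | 3.10 | 41.2 % |

Now we turn the question round. For the substrate to be used up, s would have to be nil, and it stands at 13.3 %. For this flask to be still moving, some species would have to change by 0.6 points or more over the second half of the time, so at half time it would have to lie about that far from rest.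

To test that roughly, we treat substrate with target as one pair and the two isomers as another, each pair balanced inside. Weighing the four crossing rate constants by each species' share in its pair and adding them gives a rate λ = 0.103 /h, a time constant of 9.68 h. If the substrate's distance from rest at the start, 86.7 % of the charge and more than that of any other species, fell at that rate, 0.18 percentage points would remain at half time, less than the 0.6 points needed. So we expect level rates and 86.7 % reacted.

The forecast gives "forward and back rates have come level", with 86.7 % reacted, 14.7 % target, 41.2 % isomer of the product B and 30.8 % isomer of the product A, holding that “the flask has effectively reached equilibrium”.

In the simulated flask, forward and back rates have come level: 86.7 % reacted, 14.7 % target, 41.2 % isomer of the product B and 30.8 % isomer of the product A. Left until 50.0 d, this flask shows 86.7 % reacted. One minus s, 86.7 %, is our reckoning for a neighbour flask charged with 38 mM of substrate, and that neighbour has reacted 86.7 % at 5.00 d.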